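**Retrosynthetic overview**
1. The last step frees the C6 aldehyde from its dimethyl acetal. Before it, rings C and D are opened together: C8–C15 by retro-aldol and C13–C14 by retro-Giese. This leaves a ring A/spiro-δ-lactone core with an exo-methylene lactone (C8=C14) and a C9 side chain ending in a Morita–Baylis–Hillman-type hydroxy-enal, C13H(OH)–C16(=C17H2)–C15HO.
2. Enabling feature: in ring D (C8–C14–C13–C16–C15) C8 is α and C14 is β to the C7 lactone carbonyl, and C13 and C15 are both carbinol carbons flanking the C16 exo-methylene. C13 (carbonyl-type polarity) can therefore be joined to the electrophilic C14 as a radical, and the C8 enolate so formed can take the C15 aldehyde.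
3. The hydroxy-enal comes from a C13 aldehyde by Nozaki–Hiyama–Kishi coupling. The vicinal C9 (tertiary) and C10 (quaternary) centres come from a Claisen rearrangement of an O-allyl vinylogous ester (ring A 2-formyl ketone plus an MBH-derived allyl bromide). The lactone is closed after reducing C20.
4. Ring A, with its enone and C5, comes from 4,4-dimethylcyclohexa-2,5-dienone by enantioselective conjugate vinylation; the vinyl group is the masked C6 aldehyde.
5. Ring order: A (from the starting material), then the lactone ring, then C and D together in the key step.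

Key step: step 15

Remark: kaurane numbering (C1–C20) is used for all intermediates, and the target is taken as drawn, (5R,8S,9S,10S,13S,15R). Compounds 18–20 are carried as mixtures of C13 epimers, which converge in step 15.

**Step 1**
Reactants: 1 4,4-dimethylcyclohex-2-en-1-one
Product: 2 4,4-dimethylcyclohexa-2,5-dien-1-one
Conditions: DDQ, 1,4-dioxane, reflux
Reagents that add atoms: none
Why: DDQ dehydrogenation of the enone through its dienol should give the symmetric cross-conjugated dienone, a known reaction of this substrate that forms no stereocentre.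

**Step 2**
Reactants: 2 4,4-dimethylcyclohexa-2,5-dien-1-one
Product: 3 (5R)-5-ethenyl-4,4-dimethylcyclohex-2-en-1-one
Conditions: [Rh(cod)2]PF6 (3 mol%), (R)-BINAP, potassium vinyltrifluoroborate, PhMe/H2O, 105 °C
Reagents that add atoms: potassium vinyltrifluoroborate, C=C[B-](F)(F)F.[K+]
Why: Rhodium-catalysed asymmetric 1,4-addition of an alkenylboron reagent (Hayashi–Miyaura reaction) to one of the two homotopic enone units should set C5 by ligand control, the (R)-ligand being chosen from the usual cyclohexenone face model, and it leaves the second enone as the ring A enone of the target.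

**Step 3**
Reactants: 3 (5R)-5-ethenyl-4,4-dimethylcyclohex-2-en-1-one
Product: 5 (5S)-5-(dimethoxymethyl)-4,4-dimethylcyclohex-2-en-1-one, via aldehyde 4 (not isolated)
Conditions: O3 (1 equiv), CH2Cl2, −78 °C; PPh3; then MeOSiMe3, Me3SiOTf (cat.), CH2Cl2, −78 °C
Reagents that add atoms: ozone, [O-][O+]=O; methoxytrimethylsilane, CO[Si](C)(C)C
Why: Ozone should cleave the electron-rich vinyl group in preference to the electron-poor enone C=C, and the α-branched aldehyde is acetalised at −78 °C under silyl triflate catalysis, conditions under which C5 should not enolise.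

**Step 4**
Reactants: 5 (5S)-5-(dimethoxymethyl)-4,4-dimethylcyclohex-2-en-1-one
Product: 6 (5R,6Z)-5-(dimethoxymethyl)-6-(hydroxymethylidene)-4,4-dimethylcyclohex-2-en-1-one
Conditions: NaH, HCO2Et, THF (cat. EtOH), 0 °C to rt; aq. HCl work-up
Reagents that add atoms: ethyl formate, CCOC=O
Why: Crossed Claisen condensation (α-formylation) at C10, the only enolisable position of the enone, should give the hydrogen-bonded Z-hydroxymethylene ketone without touching C5.

**Step 5**
Reactants: 7 pent-4-enal; 8 methyl acrylate
Product: 9 methyl 3-hydroxy-2-methylidenehept-6-enoate (racemic)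
Conditions: DABCO (cat.), MeOH, rt
Reagents that add atoms: none
Why: Morita–Baylis–Hillman reaction of an unhindered aliphatic aldehyde with an acrylate, whose racemic carbinol centre is removed again in step 6.

**Step 6**
Reactants: 9 methyl 3-hydroxy-2-methylidenehept-6-enoate
Product: 10 methyl (2Z)-2-(bromomethyl)hepta-2,6-dienoate
Conditions: NBS, Me2S, CH2Cl2, 0 °C to rt
Reagents that add atoms: N-bromosuccinimide, O=C1CCC(=O)N1Br
Why: Corey–Kim-type activation of the allylic alcohol followed by SN2' attack of bromide should give the rearranged primary allylic bromide as the favoured 2Z isomer (chain trans to the ester), the geometry needed in step 8.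

**Step 7**
Reactants: 6 (5R,6Z)-5-(dimethoxymethyl)-6-(hydroxymethylidene)-4,4-dimethylcyclohex-2-en-1-one; 10 methyl (2Z)-2-(bromomethyl)hepta-2,6-dienoate
Product: 11 methyl (2E)-2-({[(E)-[(6R)-6-(dimethoxymethyl)-5,5-dimethyl-2-oxocyclohex-3-en-1-ylidene]methyl]oxy}methyl)hepta-2,6-dienoate
Conditions: K2CO3, acetone, 0 °C to rt
Reagents that add atoms: none
Why: Williamson-type O-alkylation of the acidic hydroxymethylene ketone by direct SN2 at the primary allylic bromide should give the vinylogous ester with the alkoxy group anti to the ketone (E), as is usual for 2-alkoxymethylene ketones.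

**Step 8**
Reactants: 11 the O-allyl vinylogous ester
Product: 12 methyl (3S)-3-[(1S,6R)-6-(dimethoxymethyl)-1-formyl-5,5-dimethyl-2-oxocyclohex-3-en-1-yl]-2-methylidenehept-6-enoate
Conditions: PhMe, 120 °C (sealed tube), BHT (cat.)
Reagents that add atoms: none
Why: Claisen rearrangement through a chair transition state should form C9–C10 on the face of C10 anti to the pseudo-axial C5 acetal arm (allylic 1,3-strain with the exocyclic enol ether), which fixes C10, while the E enol ether and the Z allyl unit place C1 equatorial and C11 axial in the chair and so fix C9 as 9S.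

**Step 9**
Reactants: 12 the α-formyl ketone
Product: 14 (5S,6S,11R)-5-(but-3-en-1-yl)-11-(dimethoxymethyl)-10,10-dimethyl-4-methylidene-2-oxaspiro[5.5]undec-8-ene-3,7-dione, via hydroxy ester 13 (not isolated)
Conditions: NaBH4, MeOH/CH2Cl2, −78 °C; then Bu2SnO (cat.), PhMe, 110 °C
Reagents that add atoms: none
Why: Borohydride at −78 °C should reduce the C20 aldehyde far faster than the hindered conjugated ketone or the acrylate, and tin-catalysed transesterification then closes the δ-lactone under neutral conditions that spare the acetal and do not promote oxa-Michael addition to C14.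

**Step 10**
Reactants: 14 the butenyl spiro-lactone
Product: 15 3-[(5S,6S,11R)-11-(dimethoxymethyl)-10,10-dimethyl-4-methylidene-3,7-dioxo-2-oxaspiro[5.5]undec-8-en-5-yl]propanal
Conditions: O3 (1 equiv), CH2Cl2, −78 °C; PPh3
Reagents that add atoms: ozone, [O-][O+]=O
Why: Ozonolysis should be selective for the only electron-rich alkene, the terminal one, over the enone and the α-methylene lactone.

**Step 11**
Reactants: 16 2-bromoprop-2-en-1-ol
Product: 17 [(2-bromoprop-2-en-1-yl)oxy](tert-butyl)dimethylsilane
Conditions: TBSCl, imidazole, DMF, rt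
Reagents that add atoms: tert-butyldimethylsilyl chloride, CC(C)(C)[Si](C)(C)Cl
Why: Standard silylation of a primary alcohol.

**Step 12**
Reactants: 15 the C13 aldehyde; 17 [(2-bromoprop-2-en-1-yl)oxy](tert-butyl)dimethylsilane
Product: 18 (5S,6S,11R)-5-[4-({[tert-butyl(dimethyl)silyl]oxy}methyl)-3-hydroxypent-4-en-1-yl]-11-(dimethoxymethyl)-10,10-dimethyl-4-methylidene-2-oxaspiro[5.5]undec-8-ene-3,7-dione (both C13 epimers)
Conditions: CrCl2 (4 equiv), NiCl2 (2 mol%), DMF, rt; aqueous work-up
Reagents that add atoms: none
Why: Nozaki–Hiyama–Kishi coupling should add the alkenylchromium reagent only to the aldehyde (ketone, lactone and both Michael acceptors are tolerated), and C13 forms as both epimers, which does not matter because C13 becomes planar in step 15.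

**Step 13**
Reactants: 18 the silyl ether
Product: 19 (5S,6S,11R)-11-(dimethoxymethyl)-5-[3-hydroxy-4-(hydroxymethyl)pent-4-en-1-yl]-10,10-dimethyl-4-methylidene-2-oxaspiro[5.5]undec-8-ene-3,7-dione (both C13 epimers)
Conditions: HF·pyridine, pyridine/THF, 0 °C
Reagents that add atoms: none
Why: Buffered fluoride should cleave the primary silyl ether and leave the acetal, the lactone and the enone intact.

**Step 14**
Reactants: 19 the diol
Product: 20 5-[(5S,6S,11R)-11-(dimethoxymethyl)-10,10-dimethyl-4-methylidene-3,7-dioxo-2-oxaspiro[5.5]undec-8-en-5-yl]-3-hydroxy-2-methylidenepentanal (both C13 epimers)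
Conditions: TEMPO (10 mol%), PhI(OAc)2, CH2Cl2, rt
Reagents that add atoms: none
Why: Oxoammonium (TEMPO) oxidation should be selective for the primary allylic alcohol over the secondary one and stop at the enal.

**Step 15**
Reactants: 20 the hydroxy-enal
Product: 21 the C6 dimethyl acetal of the target: (5R,8S,9S,10S,13S,15R)-13,15-dihydroxy-6,6-dimethoxy-1-oxo-6,7-secokaura-2,16-dien-7,20-olide
Conditions: [Ir(dF(CF3)ppy)2(dtbbpy)]PF6 (1 mol%), quinuclidine (10 mol%), Bu4N H2PO4 (25 mol%), MeCN (0.01 M), blue LEDs, 25 °C
Reagents that add atoms: none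
Why: Proposed new method: the photo-excited iridium complex oxidises quinuclidine to its radical cation, which abstracts the phosphate-activated, allylic α-hydroxy C13–H of either C13 epimer; the planar α-hydroxyallyl radical (the formyl group sits on its nodal carbon C16, so it stays nucleophilic) closes ring C by 6-endo-trig Giese addition to C14, the C8 α-lactone radical is reduced by the reduced photocatalyst to the lactone enolate, and this closes ring D by a 5-exo-trig aldol addition to the C15 aldehyde, after which quinuclidinium returns the proton, so that the step is a redox-neutral isomerisation. The closest known reaction types are the photoredox/quinuclidine α-C–H alkylation of alcohols with acrylates and hydrogen-atom-transfer-initiated Giese/aldol radical–polar crossover annulations. C13 is controlled in the chair-like 6-endo transition state, in which the spiro-lactone holds C10 equatorial at C9, the flat allyl arm takes the pseudo-equatorial site and the small hydroxyl, hydrogen-bonded to the lactone carbonyl, the pseudo-axial one, so that C16 ends trans to C10 across ring C as in the target. C8 is then fixed by the bridged ring itself, since C15 can reach the enolate only on the face cis to C16, which is the face syn to H9 and anti to C10. C15 is controlled by an open, metal-free aldol transition state in which the aldehyde oxygen turns away from the enolate oxygen (held on the C14 side by the lactone ring), so that the new hydroxyl points endo toward C11/C12 (15R). The selectivities needed are hydrogen abstraction at C13–H (the only doubly activated, hydrogen-bond-directed C–H), attack through C13 and not C17 of the allyl radical (six- against eight-membered ring) and aldol at C15 only (C6 is masked as the acetal and C1 would give a four-membered ring).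

**Step 16**
Reactants: 21 the C6 dimethyl acetal
Product: 22 CNP0521079.1
Conditions: PPTS (cat.), acetone/H2O (10:1), 40 °C
Reagents that add atoms: water, O
Why: Mild acid-catalysed hydrolysis of the dimethyl acetal should release the C6 aldehyde without ionising the C15 allylic alcohol or epimerising C5, whose configuration is already that of the target.

**Compound list**
1 | 4,4-dimethylcyclohex-2-en-1-one | O=C1C=CC(C)(C)CC1 | starting material
2 | 4,4-dimethylcyclohexa-2,5-dien-1-one | O=C1C=CC(C)(C)C=C1 | intermediate
3 | (5R)-5-ethenyl-4,4-dimethylcyclohex-2-en-1-one | O=C1C=CC(C)(C)[C@@H](C=C)C1 | intermediate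
4 | (1S)-2,2-dimethyl-5-oxocyclohex-3-ene-1-carbaldehyde | O=C1C=CC(C)(C)[C@@H](C=O)C1 | intermediate
5 | (5S)-5-(dimethoxymethyl)-4,4-dimethylcyclohex-2-en-1-one | O=C1C=CC(C)(C)[C@@H](C(OC)OC)C1 | intermediate
6 | (5R,6Z)-5-(dimethoxymethyl)-6-(hydroxymethylidene)-4,4-dimethylcyclohex-2-en-1-one | O/C=C1\C(=O)C=CC(C)(C)[C@H]1C(OC)OC | intermediate
7 | pent-4-enal | C=CCCC=O | starting material
8 | methyl acrylate | C=CC(=O)OC | starting material
9 | methyl 3-hydroxy-2-methylidenehept-6-enoate (racemic) | C=CCCC(O)C(=C)C(=O)OC | intermediate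
10 | methyl (2Z)-2-(bromomethyl)hepta-2,6-dienoate | C=CCC/C=C(\CBr)C(=O)OC | intermediate
11 | methyl (2E)-2-({[(E)-[(6R)-6-(dimethoxymethyl)-5,5-dimethyl-2-oxocyclohex-3-en-1-ylidene]methyl]oxy}methyl)hepta-2,6-dienoate | C=CCC/C=C(\CO/C=C1/C(=O)C=CC(C)(C)[C@H]1C(OC)OC)C(=O)OC | intermediate
12 | methyl (3S)-3-[(1S,6R)-6-(dimethoxymethyl)-1-formyl-5,5-dimethyl-2-oxocyclohex-3-en-1-yl]-2-methylidenehept-6-enoate | C=C(C(=O)OC)[C@@H](CCC=C)[C@]1(C=O)C(=O)C=CC(C)(C)[C@H]1C(OC)OC | intermediate
13 | methyl (3S)-3-[(1S,6R)-6-(dimethoxymethyl)-1-(hydroxymethyl)-5,5-dimethyl-2-oxocyclohex-3-en-1-yl]-2-methylidenehept-6-enoate | C=C(C(=O)OC)[C@@H](CCC=C)[C@]1(CO)C(=O)C=CC(C)(C)[C@H]1C(OC)OC | intermediate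
14 | (5S,6S,11R)-5-(but-3-en-1-yl)-11-(dimethoxymethyl)-10,10-dimethyl-4-methylidene-2-oxaspiro[5.5]undec-8-ene-3,7-dione | C=C1C(=O)OC[C@]2(C(=O)C=CC(C)(C)[C@H]2C(OC)OC)[C@@H]1CCC=C | intermediate
15 | 3-[(5S,6S,11R)-11-(dimethoxymethyl)-10,10-dimethyl-4-methylidene-3,7-dioxo-2-oxaspiro[5.5]undec-8-en-5-yl]propanal | C=C1C(=O)OC[C@]2(C(=O)C=CC(C)(C)[C@H]2C(OC)OC)[C@@H]1CCC=O | intermediate
16 | 2-bromoprop-2-en-1-ol | C=C(Br)CO | starting material
17 | [(2-bromoprop-2-en-1-yl)oxy](tert-butyl)dimethylsilane | C=C(Br)CO[Si](C)(C)C(C)(C)C | intermediate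
18 | (5S,6S,11R)-5-[4-({[tert-butyl(dimethyl)silyl]oxy}methyl)-3-hydroxypent-4-en-1-yl]-11-(dimethoxymethyl)-10,10-dimethyl-4-methylidene-2-oxaspiro[5.5]undec-8-ene-3,7-dione (both C13 epimers) | C=C1C(=O)OC[C@]2(C(=O)C=CC(C)(C)[C@H]2C(OC)OC)[C@@H]1CCC(O)C(=C)CO[Si](C)(C)C(C)(C)C | intermediate
19 | (5S,6S,11R)-11-(dimethoxymethyl)-5-[3-hydroxy-4-(hydroxymethyl)pent-4-en-1-yl]-10,10-dimethyl-4-methylidene-2-oxaspiro[5.5]undec-8-ene-3,7-dione (both C13 epimers) | C=C1C(=O)OC[C@]2(C(=O)C=CC(C)(C)[C@H]2C(OC)OC)[C@@H]1CCC(O)C(=C)CO | intermediate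
20 | 5-[(5S,6S,11R)-11-(dimethoxymethyl)-10,10-dimethyl-4-methylidene-3,7-dioxo-2-oxaspiro[5.5]undec-8-en-5-yl]-3-hydroxy-2-methylidenepentanal (both C13 epimers) | C=C1C(=O)OC[C@]2(C(=O)C=CC(C)(C)[C@H]2C(OC)OC)[C@@H]1CCC(O)C(=C)C=O | intermediate
21 | (5R,8S,9S,10S,13S,15R)-13,15-dihydroxy-6,6-dimethoxy-1-oxo-6,7-secokaura-2,16-dien-7,20-olide (C6 dimethyl acetal of the target) | C=C1[C@@H](O)[C@]23C[C@@]1(O)CC[C@H]2[C@]1(COC3=O)C(=O)C=CC(C)(C)[C@H]1C(OC)OC | intermediate
22 | CNP0521079.1, (5R,8S,9S,10S,13S,15R)-13,15-dihydroxy-1,6-dioxo-6,7-secokaura-2,16-dien-7,20-olide | C=C1[C@@H](O)[C@]23C[C@@]1(O)CC[C@H]2[C@]1(COC3=O)C(=O)C=CC(C)(C)[C@H]1C=O | target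

**Totals**
Total step count: 16. Longest linear sequence: 13 steps (steps 1–4, 7–10, 12–16, from 1).

**Steps most likely to fail**

Step 15 (proposed new method). What may go wrong:
- The C8 enolate may be protonated before ring D closes, because ring C must first leave its chair to bring C15 to the H9 face.
- The photocatalyst may transfer energy to the ring A enone.
- Facial selectivity at C13 or at C15 may be poor.

Fallback with known reactions, making the two bonds one after the other, setting out from 18:
- The same photoredox/quinuclidine/phosphate system performs the known α-C–H alkylation of the alcohol by the acrylate unit (intramolecular Giese addition, enolate protonated) and should give the ring C hydroxy lactone F1 (C8 epimers).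
- HF·pyridine gives the diol F2.
- TEMPO/PhI(OAc)2 gives the ring C hydroxy-enal F3.
- KN(SiMe3)2/18-crown-6 (THF, −78 °C) regenerates the lactone enolate without a chelating cation, and intramolecular aldol addition closes ring D.
- The fallback comes back to the route at 21.

Step 8. What may go wrong:
- Rearrangement through a boat transition state, or from a Z enol ether, would invert C9.
- The rearrangement may be slow, with loss of the formyl group on prolonged heating.

Fallback, setting out from 9 and 6:
- Boc2O/DMAP converts 9 into the Morita–Baylis–Hillman carbonate F4.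
- Tertiary-amine-catalysed allylic alkylation (DABCO or whichever of (DHQD)2PHAL and (DHQ)2PHAL is matched to the required C9 configuration, PhMe; SN2' then SN2') of the formyl ketone 6 with F4 forms C9–C10 directly.
- The fallback comes back to the route at 12.

Step 2. What may go wrong:
- Insertion at the β-carbon next to the quaternary C4 may be slow.
- Enantioselectivity may be low.
- A second addition to the remaining enone may occur.

Fallback, setting out from 2:
- Iminium catalysis with a 9-amino-9-deoxy-epi-quinidine or 9-amino-9-deoxy-epi-quinine salt, the pseudoenantiomer chosen for the 5S product, adds nitromethane to one enone unit and should give the nitro ketone F5.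
- A Nef reaction (NaOMe, then buffered TiCl3/NH4OAc) gives aldehyde 4.
- Aldehyde 4 is acetalised as in step 3, so the fallback comes back to the route at 5.

**Further compounds**
F1 | step 15 | ring C hydroxy lactone, (5R,9R,10S,13S)-13-hydroxy-6,6-dimethoxy-1-oxo-15-[(tert-butyldimethylsilyl)oxy]-6,7:8,15-disecokaura-2,16-dien-7,20-olide (C8 epimers) | O=C1OC[C@]2(C(=O)C=CC(C)(C)[C@H]2C(OC)OC)[C@@H]3CC[C@@](O)(C(=C)CO[Si](C)(C)C(C)(C)C)CC13
F2 | step 15 | ring C diol, the 13,15-dihydroxy analogue of F1 (C8 epimers) | O=C1OC[C@]2(C(=O)C=CC(C)(C)[C@H]2C(OC)OC)[C@@H]3CC[C@@](O)(C(=C)CO)CC13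
F3 | step 15 | ring C hydroxy-enal, the 13-hydroxy-15-oxo analogue of F1 (C8 epimers) | O=C1OC[C@]2(C(=O)C=CC(C)(C)[C@H]2C(OC)OC)[C@@H]3CC[C@@](O)(C(=C)C=O)CC13
F4 | step 8 | methyl 3-[(tert-butoxycarbonyl)oxy]-2-methylidenehept-6-enoate (racemic) | C=CCCC(OC(=O)OC(C)(C)C)C(=C)C(=O)OC
F5 | step 2 | (5S)-4,4-dimethyl-5-(nitromethyl)cyclohex-2-en-1-one | O=C1C=CC(C)(C)[C@@H](C[N+](=O)[O-])C1
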